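**Retrosynthetic overview**
1. The C8 tertiary alcohol comes last, by HAT (radical/O2) Markovnikov hydration of an 8(17)-exocyclic alkene from the open α face.
2. C12–C13 is made by Ni-catalysed radical cross-electrophile coupling of a decalin primary iodide with an (R)-butenolide (E)-vinyl iodide.
3. Key step: both carbocycles form in one operation, ring A (C4–C5) then ring B (C10–C9). Cp2TiCl opens an acyclic 1,1-disubstituted C4/C18 epoxide. The single C6 carbinol steers C4, C5, C9 and C10, and the opened epoxide is already the C18 alcohol.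
4. The acyclic epoxy-diene-diol comes from 5-bromopent-1-ene, ethyl but-2-ynoate, propargyl bromide and oxirane, plus Me3Al and a sulfonium ylide. C6 is set by catalytic asymmetric propargylation.
5. The butenolide ring comes from pent-3-yn-1-ol and methyl propiolate by asymmetric alkynylation, Me2CuLi addition and lactonisation.

Assumption: labdane numbering (C1–C20, side chain C11–C16) is used for locants. Where a chiral catalyst is named, the antipode that gives the stated configuration is meant.

**Step 1**
Reactants: 1 5-bromopent-1-ene; 2 ethyl but-2-ynoate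
Product: 6 ethyl (E)-3-methylocta-2,7-dienoate, via pent-4-enylmagnesium bromide 3 (not isolated), via pent-4-enylcopper 4 (not isolated), via alkenylcopper adduct 5 (not isolated)
Conditions: Mg, THF; CuBr·SMe2 (1.1 equiv), THF–Me2S, −45 °C; 2, −78 °C; sat. aq NH4Cl at −78 °C
Reagents that add atoms: magnesium, [Mg] (in 3 only); copper(I) bromide–dimethyl sulfide, [Cu]Br.CSC (Cu in 4 and 5 only)
Why: Syn-carbocupration of the ynoate at −78 °C followed by cold protonation puts the new chain trans to the ester, which fixes the E C5=C10 alkene (organocopper addition to an alkynoate).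

**Step 2**
Reactants: 6 ethyl (E)-3-methylocta-2,7-dienoate
Product: 7 (E)-3-methylocta-2,7-dien-1-ol
Conditions: DIBAL-H (2.3 equiv), CH2Cl2, −78 °C; aq Rochelle salt
Reagents that add atoms: none
Why: DIBAL-H reduces the enoate 1,2 to the allylic alcohol and leaves both alkenes and the E geometry untouched.

**Step 3**
Reactants: 7 (E)-3-methylocta-2,7-dien-1-ol
Product: 8 (E)-3-methylocta-2,7-dienal
Conditions: activated MnO2 (15 equiv), CH2Cl2, rt
Reagents that add atoms: none
Why: MnO2 oxidises only the allylic alcohol and stops at the enal without E/Z scrambling (allylic oxidation).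

**Step 4**
Reactants: 8 (E)-3-methylocta-2,7-dienal; 9 3-bromoprop-1-yne (propargyl bromide)
Product: 11 (4S,5E)-6-methylundeca-5,10-dien-1-yn-4-ol, via trimethylsilyl ether 10 (not isolated)
Conditions: CrCl2 (10 mol %), iPr-bis(oxazolinyl)carbazole ligand (12 mol %, a single enantiomer, whichever gives (S)-10), DIPEA (30 mol %), Mn (2 equiv), TMSCl (1.5 equiv), THF, 0 °C; then K2CO3 (cat.), MeOH, rt
Reagents that add atoms: chlorotrimethylsilane, C[Si](C)(C)Cl (in 10 only)
Why: In this catalytic asymmetric Nozaki–Hiyama–Kishi propargylation the ligand-bound allenyl/propargyl-Cr(III) species adds 1,2 (SE2′) to the Si face of the enal and sets C6 as S, while TMSCl turns over chromium and the silyl ether is cleaved in the same pot.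

**Step 5**
Reactants: 11 (4S,5E)-6-methylundeca-5,10-dien-1-yn-4-ol; 12 oxirane
Product: 15 (3E,6S,7E)-4,8-dimethyltrideca-3,7,12-triene-1,6-diol, via alkenylalane 13 (not isolated), via lithium alkenylalanate 14 (not isolated)
Conditions: Me3Al (3.5 equiv), Cp2ZrCl2 (25 mol %), CH2Cl2, 0 °C → rt; evaporate, hexane–THF; n-BuLi, −78 → 0 °C; oxirane (5 equiv), 0 °C → rt; aq Rochelle salt
Reagents that add atoms: trimethylaluminium, C[Al](C)C (C17 methyl; Al in 13 and 14 only); n-butyllithium, [Li]CCCC (in 14 only)
Why: Negishi Zr-catalysed syn-carboalumination puts CH3 on C8 and Al on C9 of the terminal alkyne only (OH masked in situ as its aluminium alkoxide), and the derived alanate opens oxirane with retention, giving the E C8=C9 alkene and the C11–C12 unit in one pot.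

**Step 6**
Reactants: 15 (3E,6S,7E)-4,8-dimethyltrideca-3,7,12-triene-1,6-diol
Product: 16 (6E,8S,10E)-8,13-dihydroxy-6,10-dimethyltrideca-6,10-dien-2-one
Conditions: PdCl2 (10 mol %), Cu(OAc)2 (20 mol %), O2 (1 atm), DMA–H2O 7:1, rt
Reagents that add atoms: water, O
Why: The buffered Cu(OAc)2 variant of the Tsuji–Wacker oxidation is selective for the monosubstituted terminal alkene and gives the methyl ketone, with the trisubstituted alkenes and free alcohols as spectators.

**Step 7**
Reactants: 16 (6E,8S,10E)-8,13-dihydroxy-6,10-dimethyltrideca-6,10-dien-2-one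
Product: 17 (3E,6S,7E)-4,8-dimethyl-11-(2-methyloxiran-2-yl)undeca-3,7-diene-1,6-diol (1:1 epimers at the oxirane carbon)
Conditions: Me3S+I− (4 equiv), NaH (4 equiv), DMSO–THF, 0 °C → rt
Reagents that add atoms: trimethylsulfonium iodide, C[S+](C)C.[I-]
Why: Corey–Chaykovsky methylene transfer to the unhindered methyl ketone gives the 1,1-disubstituted epoxide, and the epimer mixture does not matter because that carbon becomes a planar radical in step 8.

**Step 8 (key step)**
Reactants: 17 (3E,6S,7E)-4,8-dimethyl-11-(2-methyloxiran-2-yl)undeca-3,7-diene-1,6-diol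
Product: 18 13,14,15,16-tetranorlabd-8(17)-ene-6α,12,18-triol (trans-decalin; 5α-H, 9α-H, 10β-CH3, 4β-CH3, 4α-CH2OH, 6α-OH equatorial, 9β-CH2CH2OH, exocyclic C8=CH2)
Conditions: Cp2TiCl2 (3 equiv), Mn dust (8 equiv), degassed THF, rt, slow addition of 17 (final about 5 mM); 1 M HCl work-up; chromatographic removal of the minor C4 epimer
Reagents that add atoms: none
Why: Proposed new method: homolytic opening of either epoxide epimer by Cp2TiCl gives the same planar tertiary C4 radical carrying CH2O[Ti], which closes 6-endo on C5 and then, as the C10 radical, 6-endo on C9 through a chair–chair array; A(1,3) strain holds H6 in the C5=C10 plane next to the C10 methyl so the C6–O bond ends equatorial (6α), the bulky CH2O[Ti] takes the equatorial 4α site (where it can also lean on O6), the two E alkenes translate into 5α-H/10β-CH3/9α-H, and the C8 radical is trapped by a second Cp2TiCl and loses β-H to give the 8(17)-alkene; the closest known reaction type is the titanocene(III) (RajanBabu–Nugent) radical cyclisation of trisubstituted epoxypolyprenes.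

**Step 9**
Reactants: 18 13,14,15,16-tetranorlabd-8(17)-ene-6α,12,18-triol
Product: 19 12-iodo-13,14,15,16-tetranorlabd-8(17)-ene-6α,18-diol
Conditions: PPh3 (1.15 equiv), I2 (1.1 equiv), imidazole (2.5 equiv), premixed, CH2Cl2, −10 → 0 °C
Reagents that add atoms: iodine, II
Why: Appel-type iodination with preformed Ph3P·I2/imidazole is an SN2 process that only the unhindered C12 primary alcohol can complete, so the neopentyl C18 and hindered secondary C6 alcohols return unchanged on work-up.

**Step 10**
Reactants: 20 pent-3-yn-1-ol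
Product: 22 (E)-4-iodopent-3-en-1-ol, via alkenylzirconocene 21 (not isolated)
Conditions: Cp2Zr(H)Cl (2.3 equiv), THF, rt → 40 °C; I2 (1.1 equiv), −20 °C
Reagents that add atoms: zirconocene chloride hydride, [H][Zr](Cl)(C1C=CC=C1)C1C=CC=C1 (Zr in 21 only); iodine, II
Why: Syn-hydrozirconation with excess Schwartz reagent equilibrates to the less hindered CH3-flanked alkenylzirconium, and iodinolysis with retention gives the E 2-iodoalkene (hydrozirconation–iodination).

**Step 11**
Reactants: 22 (E)-4-iodopent-3-en-1-ol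
Product: 23 (E)-4-iodopent-3-enal
Conditions: Dess–Martin periodinane (1.2 equiv), NaHCO3, CH2Cl2, 0 °C; used at once
Reagents that add atoms: none
Why: Buffered Dess–Martin oxidation is neutral and fast, so the β,γ-unsaturated aldehyde is obtained without migration of the double bond into conjugation.

**Step 12**
Reactants: 23 (E)-4-iodopent-3-enal; 24 methyl propiolate
Product: 26 methyl (4R,6E)-4-hydroxy-7-iodooct-6-en-2-ynoate, via methylzinc propiolate 25 (not isolated)
Conditions: Me2Zn (3 equiv), (S,S)-ProPhenol (20 mol %), Ph3P=O (40 mol %), toluene, 0–4 °C; sat. aq NH4Cl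
Reagents that add atoms: dimethylzinc, C[Zn]C (in 25 only)
Why: Zn–ProPhenol catalysed asymmetric alkynylation delivers the zinc propiolate to the Si face of the aldehyde and sets the future butenolide carbinol centre (C16) as R.

**Step 13**
Reactants: 26 methyl (4R,6E)-4-hydroxy-7-iodooct-6-en-2-ynoate
Product: 28 (5R)-5-[(2E)-3-iodobut-2-en-1-yl]-4-methylfuran-2(5H)-one, via Z-hydroxy enoate 27 (not isolated)
Conditions: Me2CuLi (2.5 equiv, from CuI and MeLi), THF, −78 °C; sat. aq NH4Cl, then rt
Reagents that add atoms: lithium dimethylcuprate, [Li+].C[Cu-]C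
Why: Syn-carbocupration of the ynoate by the Gilman reagent at −78 °C (faster than any coupling at the vinyl iodide) places CH3 on the β-carbon and leaves the carbinol cis to the ester, so the Z-hydroxy enoate lactonises on work-up without touching the stereocentre.

**Step 14**
Reactants: 19 12-iodo-13,14,15,16-tetranorlabd-8(17)-ene-6α,18-diol; 28 (5R)-5-[(2E)-3-iodobut-2-en-1-yl]-4-methylfuran-2(5H)-one
Product: 29 8(17)-alkene precursor of the target (full C25 skeleton, 6α,18-diol, E C13=C14, 16R butenolide, exocyclic C8=CH2 in place of the C8 carbinol)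
Conditions: NiI2·xH2O (10 mol %), 4,4′-di-tert-butyl-2,2′-bipyridine (10 mol %), Mn (3 equiv), NaI (25 mol %), DMPU, 25–40 °C; 28 (1.5 equiv)
Reagents that add atoms: none
Why: In this nickel-catalysed reductive cross-electrophile coupling the vinyl iodide adds oxidatively to Ni(0), the primary C12 radical from the alkyl iodide is captured by vinyl–Ni(II), and reductive elimination forms C12–C13 with retention of the E geometry under neutral conditions that tolerate the free diol, the exocyclic alkene and the butenolide.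

**Step 15**
Reactants: 29 8(17)-alkene precursor of the target
Product: 31 target CNP0147582.1 (6α,8α,18-triol), via 8α-hydroperoxide 30 (not isolated)
Conditions: Co(acac)2 (20 mol %), PhSiH3 (2 equiv), O2 (1 atm), THF, 0 °C → rt, stopped at consumption of 29; then PPh3
Reagents that add atoms: dioxygen, O=O
Why: In this Mukaiyama HAT hydration Co–H transfers H• fastest to the unhindered =CH2 of the 1,1-disubstituted alkene (the trisubstituted C13=C14 and the electron-poor β,β-disubstituted butenolide react more slowly), and the tertiary C8 radical takes up O2 from the α face because the β face is blocked by the syn-axial C10 methyl and the C9 chain, giving 8α-OH/8β-CH3 after O–O reduction.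

**Compound list**
1 | 5-bromopent-1-ene | C=CCCCBr | starting material
2 | ethyl but-2-ynoate | CC#CC(=O)OCC | starting material
3 | pent-4-enylmagnesium bromide | C=CCCC[Mg]Br | intermediate
4 | pent-4-enylcopper | C=CCCC[Cu] | intermediate
5 | ethyl (Z)-2-cuprio-3-methylocta-2,7-dienoate | C=CCCC/C(C)=C(\[Cu])C(=O)OCC | intermediate
6 | ethyl (E)-3-methylocta-2,7-dienoate | C=CCCC/C(C)=C/C(=O)OCC | intermediate
7 | (E)-3-methylocta-2,7-dien-1-ol | C=CCCC/C(C)=C/CO | intermediate
8 | (E)-3-methylocta-2,7-dienal | C=CCCC/C(C)=C/C=O | intermediate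
9 | 3-bromoprop-1-yne | C#CCBr | starting material
10 | trimethylsilyl ether of 11 | C=CCCC/C(C)=C/[C@@H](O[Si](C)(C)C)CC#C | intermediate
11 | (4S,5E)-6-methylundeca-5,10-dien-1-yn-4-ol | C=CCCC/C(C)=C/[C@@H](O)CC#C | intermediate
12 | oxirane | C1CO1 | starting material
13 | (E)-alkenyl(dimethyl)alane, O-dimethylaluminium alkoxide | C=CCCC/C(C)=C/[C@@H](O[Al](C)C)C/C(C)=C/[Al](C)C | intermediate
14 | lithium alkenyl(butyl)dimethylalanate | [Li+].C=CCCC/C(C)=C/[C@@H](O[Al](C)C)C/C(C)=C/[Al-](C)(C)CCCC | intermediate
15 | (3E,6S,7E)-4,8-dimethyltrideca-3,7,12-triene-1,6-diol | C=CCCC/C(C)=C/[C@@H](O)C/C(C)=C/CCO | intermediate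
16 | (6E,8S,10E)-8,13-dihydroxy-6,10-dimethyltrideca-6,10-dien-2-one | CC(=O)CCC/C(C)=C/[C@@H](O)C/C(C)=C/CCO | intermediate
17 | (3E,6S,7E)-4,8-dimethyl-11-(2-methyloxiran-2-yl)undeca-3,7-diene-1,6-diol (both oxirane epimers) | CC1(CO1)CCC/C(C)=C/[C@@H](O)C/C(C)=C/CCO | intermediate
18 | 13,14,15,16-tetranorlabd-8(17)-ene-6α,12,18-triol | OCC[C@@H]1[C@@]2(C)CCC[C@@](C)(CO)[C@@H]2[C@@H](O)CC1=C | intermediate
19 | 12-iodo-13,14,15,16-tetranorlabd-8(17)-ene-6α,18-diol | ICC[C@@H]1[C@@]2(C)CCC[C@@](C)(CO)[C@@H]2[C@@H](O)CC1=C | intermediate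
20 | pent-3-yn-1-ol | CC#CCCO | starting material
21 | (E)-alkenylzirconocene chloride, O-zirconated (Cp drawn η1) | C/C(=C\CCO[Zr](Cl)(C1C=CC=C1)C1C=CC=C1)[Zr](Cl)(C1C=CC=C1)C1C=CC=C1 | intermediate
22 | (E)-4-iodopent-3-en-1-ol | OCC/C=C(\C)I | intermediate
23 | (E)-4-iodopent-3-enal | O=CC/C=C(\C)I | intermediate
24 | methyl propiolate | C#CC(=O)OC | starting material
25 | methyl 3-(methylzincio)prop-2-ynoate | COC(=O)C#C[Zn]C | intermediate
26 | methyl (4R,6E)-4-hydroxy-7-iodooct-6-en-2-ynoate | COC(=O)C#C[C@H](O)C/C=C(\C)I | intermediate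
27 | methyl (2Z,4R,6E)-4-hydroxy-7-iodo-3-methylocta-2,6-dienoate | COC(=O)/C=C(/C)[C@H](O)C/C=C(\C)I | intermediate
28 | (5R)-5-[(2E)-3-iodobut-2-en-1-yl]-4-methylfuran-2(5H)-one | CC1=CC(=O)O[C@@H]1C/C=C(\C)I | intermediate
29 | 8(17)-alkene precursor of the target | CC1=CC(=O)O[C@@H]1C/C=C(\C)CC[C@@H]1[C@@]2(C)CCC[C@@](C)(CO)[C@@H]2[C@@H](O)CC1=C | intermediate
30 | 8α-hydroperoxide | CC1=CC(=O)O[C@@H]1C/C=C(\C)CC[C@@H]1[C@@]2(C)CCC[C@@](C)(CO)[C@@H]2[C@@H](O)C[C@@]1(C)OO | intermediate
31 | CNP0147582.1, (5R)-5-{(2E)-5-[(1R,2R,4S,4aR,5R,8aS)-2,4-dihydroxy-5-(hydroxymethyl)-2,5,8a-trimethyldecahydronaphthalen-1-yl]-3-methylpent-2-en-1-yl}-4-methylfuran-2(5H)-one | CC1=CC(=O)O[C@@H]1C/C=C(\C)CC[C@@H]1[C@@]2(C)CCC[C@@](C)(CO)[C@@H]2[C@@H](O)C[C@@]1(C)O | target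

**Step count**
Total: 15 steps. Longest linear sequence: 11 steps (steps 1–9, 14 and 15). Steps 10–13 build the butenolide branch in parallel.

**Steps most likely to fail**

Step 8 (yield, face selection by C6, and the C4 epimer ratio). The fallback keeps the same C4 radical but generates it without titanium on O18. It sets out from 17, which is isomerised with diethylaluminium 2,2,6,6-tetramethylpiperidide to the allylic alcohol (3E,6S,7E)-4,8-dimethyl-12-methylidenetrideca-3,7-diene-1,6,13-triol F1. A Co(salen)Cl/PhSiH3 (catalytic) MHAT cycloisomerisation under argon then adds H• to the 1,1-disubstituted alkene. The same 6-endo/6-endo bicyclisation follows, and Co(II) takes H• back from the C8 radical. The sequence returns to the route at 18.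

Step 14 (homodimerisation or reduction instead of cross-coupling). The fallback replaces the reductive coupling by a two-electron B-alkyl Suzuki–Miyaura coupling. It sets out from 19, which is silylated (TESCl, imidazole) to the 6,18-bis(triethylsilyl) ether of 19 F2. Treatment with t-BuLi and then B-methoxy-9-BBN gives the lithium alkyl(methoxy)-9-BBN borate F3. This is coupled with 28 (Pd(dppf)Cl2, AsPh3, aq K3PO4, DMF) to give the 6,18-bis(triethylsilyl) ether of 29 F4. HF·pyridine then returns to the route at 29.

Step 15 (chemoselectivity against C13=C14 and the α/β ratio at C8). The fallback switches from HAT to ionic electrophilic hydration, which discriminates strongly for 1,1-disubstituted over trisubstituted alkenes. It sets out from 29. Hg(OAc)2 in THF–H2O followed by aq NaCl gives the 17-chloromercurio-8α-ol F5, with water entering C8 from the open α face. Neutral demercuration with Bu3SnH then gives 31.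

**Further compounds**
F1 | step 8 | (3E,6S,7E)-4,8-dimethyl-12-methylidenetrideca-3,7-diene-1,6,13-triol | C=C(CO)CCC/C(C)=C/[C@@H](O)C/C(C)=C/CCO
F2 | step 14 | 6,18-bis(triethylsilyl) ether of 19 | ICC[C@@H]1[C@@]2(C)CCC[C@@](C)(CO[Si](CC)(CC)CC)[C@@H]2[C@@H](O[Si](CC)(CC)CC)CC1=C
F3 | step 14 | lithium alkyl(methoxy)-9-BBN borate | [Li+].CO[B-]1(CC[C@@H]2[C@@]3(C)CCC[C@@](C)(CO[Si](CC)(CC)CC)[C@@H]3[C@@H](O[Si](CC)(CC)CC)CC2=C)C2CCCC1CCC2
F4 | step 14 | 6,18-bis(triethylsilyl) ether of 29 | CC1=CC(=O)O[C@@H]1C/C=C(\C)CC[C@@H]1[C@@]2(C)CCC[C@@](C)(CO[Si](CC)(CC)CC)[C@@H]2[C@@H](O[Si](CC)(CC)CC)CC1=C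
F5 | step 15 | 17-chloromercurio-8α-ol | CC1=CC(=O)O[C@@H]1C/C=C(\C)CC[C@@H]1[C@@]2(C)CCC[C@@](C)(CO)[C@@H]2[C@@H](O)C[C@@]1(C[Hg]Cl)O
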